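**Plan**

1. Numbering of the side chain: C1 (ArOCH2), C2 and C3 (oxirane CH and CMe), C4 (CH2), C5–C8 (lactone OCH, CH2, C(Me)OH, C=O).
2. Retrosynthetic cuts, in order: the aryl ether O–C1, the C7–OH bond (hydration of a C6=C7 butenolide), the lactone O–C8 bond, then C6=C7 and C5–O together. This leaves a C1–C6 epoxy aldehyde, nitrosobenzene and a propionate phosphonate.
3. Enabling feature: the lactone carbinol C5 is the α-carbon of the C6 aldehyde that ozonolysis of (2R,3R)-2,3-epoxygeraniol exposes, and C7–C8 with its methyl is a propionate unit. One flask can therefore oxygenate C5 and attach C7–C8 as a Z-enoate that is poised to lactonise.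
4. Forward order: the oxirane ring is made first (step 1), the chain is extended at C6 in step 4, the lactone ring closes in step 5, and the preformed coumarin is attached last because its 3,4-olefin would not survive ozone or the radical hydration.
5. Stereochemistry: C2/C3 come from the Sharpless epoxidation with D-(−)-diethyl tartrate, C5 from L-proline (catalyst control), and C7 from substrate control (oxygen enters the C7 radical anti to the C5 substituent).

Key step: step 4

Remark: 7-hydroxy-8-methoxycoumarin and phosphonate 6 are taken as purchasable; TBDPS = tert-butyldiphenylsilyl; the C5 descriptor reads R in 7–11 and S in 12, 13 and 15 only because the CIP ranking of C4 and C6 changes, the centre itself is never inverted.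

**Route**

Step 1
Reactants: 1 geraniol
Product: 2 (2R,3R)-2,3-epoxygeraniol
Conditions: Ti(OiPr)4 (cat.), D-(−)-diethyl tartrate (cat.), t-BuOOH, 4 Å MS, CH2Cl2, −20 °C
Reagents that add atoms: tert-butyl hydroperoxide, CC(C)(C)OO
Why: In this Sharpless asymmetric epoxidation the titanium–tartrate complex binds the allylic hydroxyl, so only the 2,3-olefin is epoxidised, and D-(−)-diethyl tartrate should deliver oxygen to the face that sets C2 and C3 together as R,R with the E geometry retained.

Step 2
Reactants: 2 (2R,3R)-2,3-epoxygeraniol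
Product: 3 (2R,3R)-2,3-epoxygeranyl TBDPS ether
Conditions: TBDPSCl, imidazole, CH2Cl2, 0 °C → rt
Reagents that add atoms: tert-butyl(chloro)diphenylsilane, CC(C)(C)[Si](Cl)(c1ccccc1)c1ccccc1
Why: Imidazole-mediated silylation of the primary hydroxyl (silyl ether formation) leaves the oxirane untouched and installs a group that should withstand ozone, proline, the phosphonate anion, zinc in acetic acid and the radical hydration.

Step 3
Reactants: 3 (2R,3R)-2,3-epoxygeranyl TBDPS ether
Product: 4 3-[(2R,3R)-3-(TBDPS-oxymethyl)-2-methyloxiran-2-yl]propanal (the C1–C6 aldehyde)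
Conditions: O3, CH2Cl2, −78 °C; then Me2S, −78 °C → rt
Reagents that add atoms: ozone, [O-][O+]=O
Why: Ozonolysis with reductive work-up cleaves the only remaining C=C (the trisubstituted 6,7-olefin) to the C6 aldehyde and acetone, while the oxirane and the silyl ether are inert at −78 °C.

Step 4
Reactants: 4 3-[(2R,3R)-3-(TBDPS-oxymethyl)-2-methyloxiran-2-yl]propanal; 5 nitrosobenzene; 6 ethyl 2-(diphenoxyphosphoryl)propanoate
Product: 8 ethyl (2Z,4R)-2-methyl-4-(N-phenylaminooxy)-5-[(2R,3R)-3-(TBDPS-oxymethyl)-2-methyloxiran-2-yl]pent-2-enoate, via α-aminoxy aldehyde 7 (not isolated)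
Conditions: L-proline (20 mol %), MeCN, −20 °C; then Na salt of 6 (from NaH, THF, 0 °C), −40 → 0 °C
Reagents that add atoms: none
Why: L-Proline condenses with 4 to the E-enamine, whose C5 attacks the oxygen of nitrosobenzene while the carboxylic acid protonates the nitroso nitrogen, so the C5–O bond forms on one enamine face and hydrolysis releases 7; the sodium phosphonate then adds to C6 of 7 and the oxaphosphetane collapses to the C6=C7 bond. The closest known reaction type is the proline-catalysed α-aminoxylation of aldehydes run in tandem with a Horner–Wadsworth–Emmons olefination, here with an Ando-type diaryl phosphonate. No ring is closed in this step. The new stereocentre C5 is set by the catalyst (L-proline should give the R aldehyde, which becomes the S centre of the target once C6 is saturated), and the remote (2R,3R)-oxirane should have no influence. The step needs O- over N-attack (secured by acid activation of the basic nitroso nitrogen), one enamine face (the hydrogen-bonded transition state) and Z geometry (kinetically controlled collapse of the diaryl phosphonate adduct, reinforced by the α-oxygenated branch of 7). The substrate helps because the oxirane lies γ,δ to the carbonyl and offers no β-leaving group, and immediate olefination removes the configurationally labile α-oxy aldehyde before it can epimerise.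

Step 5
Reactants: 8 ethyl (2Z,4R)-2-methyl-4-(N-phenylaminooxy)-5-[(2R,3R)-3-(TBDPS-oxymethyl)-2-methyloxiran-2-yl]pent-2-enoate
Product: 10 (5R)-3-methyl-5-{[(2R,3R)-3-(TBDPS-oxymethyl)-2-methyloxiran-2-yl]methyl}furan-2(5H)-one, via Z-γ-hydroxy enoate 9 (not isolated)
Conditions: Zn dust, AcOH, THF, 0 °C → rt
Reagents that add atoms: none
Why: Reductive N–O cleavage by zinc in acetic acid frees the C5 hydroxyl, which the Z geometry holds next to the ester, so lactonisation (intramolecular transesterification) to the α-methylbutenolide should follow in the same flask without touching the C5–O bond.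

Step 6
Reactants: 10 (5R)-3-methyl-5-{[(2R,3R)-3-(TBDPS-oxymethyl)-2-methyloxiran-2-yl]methyl}furan-2(5H)-one
Product: 12 (3R,5S)-3-hydroxy-3-methyl-5-{[(2R,3R)-3-(TBDPS-oxymethyl)-2-methyloxiran-2-yl]methyl}oxolan-2-one, via C7 hydroperoxide 11 (not isolated)
Conditions: Mn(dpm)3 (cat.), PhSiH3, O2 (1 atm), i-PrOH/CH2Cl2, 0 °C; then P(OEt)3
Reagents that add atoms: dioxygen, O=O
Why: In this Mukaiyama-type hydrogen-atom-transfer hydration the manganese hydride gives hydrogen to C6, the planar tertiary α-acyl radical at C7 should capture O2 on the ring face anti to the C5 substituent (hydroxyl trans to the side chain, 7R), and the phosphite reduces the hydroperoxide.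

Step 7
Reactants: 12 (3R,5S)-3-hydroxy-3-methyl-5-{[(2R,3R)-3-(TBDPS-oxymethyl)-2-methyloxiran-2-yl]methyl}oxolan-2-one
Product: 13 (3R,5S)-3-hydroxy-5-{[(2R,3R)-3-(hydroxymethyl)-2-methyloxiran-2-yl]methyl}-3-methyloxolan-2-one
Conditions: TBAF, AcOH, THF, 0 °C → rt
Reagents that add atoms: none
Why: Fluoride desilylation buffered with acetic acid protonates the C1 alkoxide as it forms, which should suppress Payne rearrangement of the epoxy alcohol and attack on the lactone.

Step 8
Reactants: 13 (3R,5S)-3-hydroxy-5-{[(2R,3R)-3-(hydroxymethyl)-2-methyloxiran-2-yl]methyl}-3-methyloxolan-2-one; 14 7-hydroxy-8-methoxycoumarin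
Product: 15 7-{[(2R,3R)-3-{[(2S,4R)-4-hydroxy-4-methyl-5-oxooxolan-2-yl]methyl}-3-methyloxiran-2-yl]methoxy}-8-methoxy-2H-chromen-2-one (target)
Conditions: PPh3, DIAD, THF, 0 °C → rt
Reagents that add atoms: none
Why: In this Mitsunobu etherification the acidic coumarin phenol displaces the oxyphosphonium group at the primary C1, no stereocentre is involved, and the tertiary C7 hydroxyl is too hindered to be activated.

**Compound list**

1 | geraniol | CC(C)=CCC/C(C)=C/CO | starting material
2 | (2R,3R)-2,3-epoxygeraniol, [(2R,3R)-3-methyl-3-(4-methylpent-3-enyl)oxiran-2-yl]methanol | OC[C@H]1O[C@]1(C)CCC=C(C)C | intermediate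
3 | (2R,3R)-2,3-epoxygeranyl TBDPS ether | CC(C)(C)[Si](OC[C@H]1O[C@]1(C)CCC=C(C)C)(c1ccccc1)c1ccccc1 | intermediate
4 | 3-[(2R,3R)-3-(TBDPS-oxymethyl)-2-methyloxiran-2-yl]propanal | CC(C)(C)[Si](OC[C@H]1O[C@]1(C)CCC=O)(c1ccccc1)c1ccccc1 | intermediate
5 | nitrosobenzene | O=Nc1ccccc1 | starting material
6 | ethyl 2-(diphenoxyphosphoryl)propanoate (racemic) | CCOC(=O)C(C)P(=O)(Oc1ccccc1)Oc1ccccc1 | starting material
7 | (2R)-2-(N-phenylaminooxy)-3-[(2R,3R)-3-(TBDPS-oxymethyl)-2-methyloxiran-2-yl]propanal | CC(C)(C)[Si](OC[C@H]1O[C@]1(C)C[C@@H](ONc1ccccc1)C=O)(c1ccccc1)c1ccccc1 | intermediate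
8 | ethyl (2Z,4R)-2-methyl-4-(N-phenylaminooxy)-5-[(2R,3R)-3-(TBDPS-oxymethyl)-2-methyloxiran-2-yl]pent-2-enoate | CC(C)(C)[Si](OC[C@H]1O[C@]1(C)C[C@@H](ONc1ccccc1)/C=C(/C)C(=O)OCC)(c1ccccc1)c1ccccc1 | intermediate
9 | ethyl (2Z,4R)-4-hydroxy-2-methyl-5-[(2R,3R)-3-(TBDPS-oxymethyl)-2-methyloxiran-2-yl]pent-2-enoate | CC(C)(C)[Si](OC[C@H]1O[C@]1(C)C[C@@H](O)/C=C(/C)C(=O)OCC)(c1ccccc1)c1ccccc1 | intermediate
10 | (5R)-3-methyl-5-{[(2R,3R)-3-(TBDPS-oxymethyl)-2-methyloxiran-2-yl]methyl}furan-2(5H)-one | CC(C)(C)[Si](OC[C@H]1O[C@]1(C)C[C@@H]1C=C(C)C(=O)O1)(c1ccccc1)c1ccccc1 | intermediate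
11 | (3R,5R)-3-hydroperoxy-3-methyl-5-{[(2R,3R)-3-(TBDPS-oxymethyl)-2-methyloxiran-2-yl]methyl}oxolan-2-one, OOH trans to the side chain | CC(C)(C)[Si](OC[C@H]1O[C@]1(C)C[C@@H]1C[C@@](C)(OO)C(=O)O1)(c1ccccc1)c1ccccc1 | intermediate
12 | (3R,5S)-3-hydroxy-3-methyl-5-{[(2R,3R)-3-(TBDPS-oxymethyl)-2-methyloxiran-2-yl]methyl}oxolan-2-one, OH trans to the side chain | CC(C)(C)[Si](OC[C@H]1O[C@]1(C)C[C@@H]1C[C@@](C)(O)C(=O)O1)(c1ccccc1)c1ccccc1 | intermediate
13 | (3R,5S)-3-hydroxy-5-{[(2R,3R)-3-(hydroxymethyl)-2-methyloxiran-2-yl]methyl}-3-methyloxolan-2-one | OC[C@H]1O[C@]1(C)C[C@@H]1C[C@@](C)(O)C(=O)O1 | intermediate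
14 | 7-hydroxy-8-methoxycoumarin | COc1c(O)ccc2ccc(=O)oc12 | starting material
15 | 7-{[(2R,3R)-3-{[(2S,4R)-4-hydroxy-4-methyl-5-oxooxolan-2-yl]methyl}-3-methyloxiran-2-yl]methoxy}-8-methoxy-2H-chromen-2-one | COc1c(OC[C@H]2O[C@]2(C)C[C@@H]2C[C@@](C)(O)C(=O)O2)ccc2ccc(=O)oc12 | target

**Step count and risks**

Total step count: 8. Longest linear sequence: 8 steps (1 → 15); 14 enters in the last step.

Steps most likely to fail:

Step 4. The labile α-aminoxy aldehyde may epimerise at C5 or lose its N–O bond by base-induced fragmentation when the phosphonate anion is added. Z control may also erode in the MeCN/THF mixture, and the enamine could be alkylated by the oxirane. The fallback separates oxygenation from olefination and avoids the N–O bond altogether. Setting out from 4, α-benzoyloxylation with dibenzoyl peroxide catalysed by (R)-α,α-diphenylprolinol trimethylsilyl ether in THF at 0 °C would give the isolable (2R)-2-benzoyloxy aldehyde F1. This is enamine catalysis under steric shielding, and the R catalyst is the enantiomer expected to give the 2R aldehyde. A separate Z-selective Horner–Wadsworth–Emmons reaction with the sodium salt of 6 in THF at −78 °C would give the Z-γ-benzoyloxy enoate F2. Catalytic K2CO3 in MeOH at 0 °C, stopped as soon as F2 is consumed, would remove the benzoate, and the freed C5 alkoxide would lactonise, so the route is rejoined at 10 and step 5 is bypassed.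

Step 6. Oxygen capture by the planar C7 radical may show poor facial discrimination, since the controlling C5 substituent sits 1,3 to the radical, and the radical may be reduced without being oxygenated. The fallback replaces the radical by an enolate. Setting out from 10, conjugate reduction (NiCl2·6H2O, NaBH4, MeOH, 0 °C) would give the saturated α-methyl lactone F3 as a mixture of C7 epimers, which converge on enolisation. Enolate hydroxylation (NaHMDS, THF, −78 °C; then 2-(phenylsulfonyl)-3-phenyloxaziridine) would deliver oxygen to the enolate face anti to the C5 substituent, rejoining the route at 12.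

Step 8. Activation of C1 beside an oxirane may be diverted by participation of the neighbouring epoxide oxygen, the ortho-methoxy phenol may couple slowly, and removal of phosphine oxide and hydrazide at the last stage may cost material. The fallback replaces redox activation by a sulfonate displacement. Setting out from 13, selective sulfonylation of the primary hydroxyl (TsCl, Et3N, DMAP cat., CH2Cl2, 0 °C; the tertiary C7 hydroxyl should not react) would give the epoxy tosylate F4. Williamson alkylation of 14 (K2CO3, DMF, rt) by SN2 at C1 would then give 15.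

**Further compounds**

F1 | step 4 | (2R)-2-benzoyloxy-3-[(2R,3R)-3-(TBDPS-oxymethyl)-2-methyloxiran-2-yl]propanal | CC(C)(C)[Si](OC[C@H]1O[C@]1(C)C[C@@H](OC(=O)c1ccccc1)C=O)(c1ccccc1)c1ccccc1
F2 | step 4 | ethyl (2Z,4R)-4-benzoyloxy-2-methyl-5-[(2R,3R)-3-(TBDPS-oxymethyl)-2-methyloxiran-2-yl]pent-2-enoate | CC(C)(C)[Si](OC[C@H]1O[C@]1(C)C[C@@H](OC(=O)c1ccccc1)/C=C(/C)C(=O)OCC)(c1ccccc1)c1ccccc1
F3 | step 6 | (5S)-3-methyl-5-{[(2R,3R)-3-(TBDPS-oxymethyl)-2-methyloxiran-2-yl]methyl}oxolan-2-one, mixture of epimers at the methyl-bearing carbon | CC(C)(C)[Si](OC[C@H]1O[C@]1(C)C[C@@H]1CC(C)C(=O)O1)(c1ccccc1)c1ccccc1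
F4 | step 8 | [(2R,3R)-3-{[(2S,4R)-4-hydroxy-4-methyl-5-oxooxolan-2-yl]methyl}-3-methyloxiran-2-yl]methyl 4-methylbenzenesulfonate | Cc1ccc(cc1)S(=O)(=O)OC[C@H]1O[C@]1(C)C[C@@H]1C[C@@](C)(O)C(=O)O1
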